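The earlier runs and the new flask were generated by integration for an exercise; noise was put on by code.

Ask how much product the amber flask holds at 80 min, how near c(partner) stands to saturation at 40 min, and which change pays.

the same everywhere: substrate 0.072 M; free catalyst 48 µM
- amber: solid reagent 0.288 M; the very flask that is asked about, followed so far
- ochre: solid reagent 0.58 M; run made earlier
- flask: solid reagent 0.288 M; time 80 min

| run | time / min | product / % | substrate / % |
|---|---|---|---|
| amber | 2.00 | 0.4 | 99.7 |
| amber | 6.00 | 2.4 | 99.6 |
| amber | 10.0 | 3.6 | 97.4 |
| amber | 15.0 | 5.5 | 95.4 |
| ochre | 20.0 | 4.7 | 94.3 |
| ochre | 40.0 | 14.9 | 86.3 |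
| ochre | 60.0 | 24.0 | 78.0 |
| ochre | 80.0 | 32.7 | 68.0 |

(readings scatter by 1 percentage point)

- the product standing at 80 min, as a percentage of the substrate charged
- concentration of partner in solution at 40 min, in percent of saturation
- the change that raises the amount of product at 80 min, in percent of the substrate charged most ("none" if none brings more than 2 percentage points) (south / south-west / north / none)
- amount of product at 80 min, in percent of the substrate charged, after north

- south: doubling the solubility of the solid reagent, all else as stated
- south-west: doubling the dissolution coefficient of the solid reagent, all else as stated
- north: doubling the amount of free catalyst, all else as stated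

- given per volume of solution although it is solid: solid reagent
- at the start none of the solid reagent is in solution
- partner is what solid reagent becomes in solution

Take the symmetric case as the zero of the scale: a rate blind to the solid reagent gives a slope ratio of 1. The ochre charge of solid reagent is 2.01 times the amber one, yet the mean slope of ochre over amber reads 1.11, over different spans, with a scatter of 1 percentage point on the last amber reading of 5.5%. So use the bench rule of constant pace: the catalyst's pace, the turnover frequency 6.13 min⁻¹, is the moles of product made per mole of catalyst charged per minute, read here from the ochre run. The amber flask has the same substrate and catalyst charges, so commit to 32.7%.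

Find the border by a ratio: at this pace the amber substrate charge lasts 245 min, and past that the rule promises more product than was charged. The time asked for is a third of that span. Doubled catalyst, if the rate follows it, which neither run tests, gives 65.4%, and at that pace the charge lasts 122 min; hold that number loosely.

The forecast gives 30%, 92%, north and 50%, on the ground that “Doubling the solid barely changes the rate, so dissolution is not limiting”. Its product figure stands lower than mine.

The amber flask gives 31.7% of product, and 55.1% after north. Its c(partner) stands at 69.1% of saturation at 40.0 min. On the amber flask north gains 23 points, more than south with 7.7 points or south-west with 3 points.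

    partner + free catalyst → catalyst intermediate A (k = 24.0 M⁻¹ s⁻¹)
    catalyst intermediate A → by-product + catalyst intermediate B (k = 0.250 s⁻¹)
    catalyst intermediate B → catalyst intermediate C (k = 1.80 s⁻¹)
    substrate + catalyst intermediate C ⇌ catalyst intermediate D (K = 43.0 M⁻¹, k = 20.0 M⁻¹ s⁻¹)
    catalyst intermediate D → catalyst intermediate E (k = 15.0 s⁻¹)
    catalyst intermediate E ⇌ free catalyst + product (K = 0.100 M, k = 1.50 s⁻¹)
    solid reagent ⇌ partner, rate k7*(cs7 - [partner]) while solid is left; crystals form when [partner] > cs7 (solubility = 21.0 mM, k = 9.80 × 10⁻⁴ s⁻¹)

The amber flask is not at rest at 80.0 min, with 68.3% of its substrate still unreacted. Ten times the time adds 68 points of product, reaching 100% at 800 min with substrate at 0%. The catalyst then stands as catalyst intermediate C at 100%, free catalyst at 0%, while solid reagent keeps 67.7% of its charge.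

Carry the pace to the neighbour charged with 0.12 M of substrate: 6.13 min⁻¹ gives 19.6% at 80.0 min. The computed flask gives 19.7%.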